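The readings stem from a simulated flask on assumed constants; scatter was added.

Count the target and the open intermediate together: their sum, as a fraction of the charge, measures the starting material that got through. Once the sum stops climbing, count the rest as lost.

common to all: starting material 35 mM

| flask | partner | capture agent | remark | time |
|---|---|---|---|---|
| winter | 54 mM | 0.70 mM | run made earlier |  |
| noon | 85 mM | 0.70 mM | run made earlier |  |
| flask | 38.5 mM | 0.700 mM |  | 5.0 d |

- winter (time / d: open intermediate / %, target / %): 0.333: 22.9, 0.2; 0.625: 32.2, 3.8; 1.67: 33.1, 12.9; 3.00: 19.0, 29.5
- noon (time / d: open intermediate / %, target / %): 0.333: 20.1, 0; 0.625: 30.1, 2.5; 1.67: 19.0, 19.0; 3.00: 6.7, 31.5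

(scatter of a reading: 1 percentage point)



* time up to 5.0 d at which open intermediate stands highest
* the amount of open intermediate, in percent of the starting material charged, at that time

1. Read the last rows. The sum is 48.5% in the winter run and 38.2% in the noon run, where the row before already gave 38.0%.

2. Turn each sum into loss odds, lost per molecule through, and divide by the equivalents of partner. Winter gives 0.688 and noon 0.666. Call their mean, 0.677, K: the loss odds per equivalent of partner, a selectivity factor. Both runs charge the same starting material, so dividing by it is a bet.

3. Fold in the flask: 1.10 equivalents give a share through of 57.3%.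

4. Test it: a share is not a peak. The highest open intermediate reading per share is 0.682 in winter and 0.788 at noon, so my reckoning puts the flask's peak between 39.1% and 45.2%. K holds no time.

The forecast gives 41% at 1.2 d, inside that range: “More partner lowers this plateau.”

The flask peaks at 44.0% at 1.35 d, and the forecast held.

    starting material → open intermediate (k = 6.20 × 10⁻⁴ min⁻¹)
    partner → second intermediate (k = 5.40 × 10⁻⁴ min⁻¹)
    open intermediate + second intermediate → target (k = 0.0150 L mol⁻¹ min⁻¹)
    2 second intermediate → homo product (k = 4.30 × 10⁻⁴ L mol⁻¹ min⁻¹)
    starting material + second intermediate → side product (k = 0.0810 L mol⁻¹ min⁻¹)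
    open intermediate + capture agent → trapped intermediate (k = 0.230 L mol⁻¹ min⁻¹)

Here is the fork: starting material opens, or meets second intermediate and becomes side product. At 5.00 d the flask's target and open intermediate sum to 55.5%, against the reckoned 57.3%. Now cut starting material to 21 mM, with partner unchanged: K gives a share of 44.6%. That neighbour's sum at 5.00 d is 49.2%, its open intermediate peaks at 38.8%, and its side product reaches 47.5%, more than the flask's 42.5%.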